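## Analysis of the target

Compound 26 is a twofold-symmetric dimer. Two 2,2-dimethylchroman units, each a benzene ring (ring A, ring A') fused to a dihydropyran (ring B, ring B'), are joined at C6 and C6' through one methine carbon that also carries a 5-methylhexyl chain. Each arene is hexasubstituted: OH at C5, the bridge at C6, OH at C7, a 2-methylbutanoyl group at C8, the pyran oxygen O1 at C8a and the pyran carbon C4 at C4a.

There are only two stereocentres, the α-carbons of the two acyl groups, both (R). They are separated by the whole bis-arene and cannot control each other. The bridge methine is not stereogenic while both halves are identical, so every epimerised acyl group appears as a diastereomer.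

The sensitive points are these α-carbons (enolisable next to an aryl ketone), the oxidisable phloroglucinol-type nuclei, and the doubly benzylic bridge, which acid can cleave through an ortho-quinone methide while the arenes carry no acyl group.

The difficulty is regiochemical. The three oxygens of each ring are in three different states (hydrogen-bonded OH, free OH, ring ether), and classical phloroglucinol chemistry has trouble telling C6 from C8 and O5 from O7.

The strategy rests on reading ring A as two three-carbon pieces. C5(OH)–C6(bridge)–C7(O) is what a ketene carbon joined to a siloxyalkyne delivers. C8–C8a(O1)–C4a is the enol-ether segment of a 3-alkoxycyclobutenone that already contains ring B. Both arenes can therefore be built, with every substituent in place, rather than decorated.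

## Retrosynthetic reasoning

**Acyl groups (26 to 23 and 25).** The two C8–C(=O) bonds are cut last. In 23, C8 and C8' are the only unsubstituted ring positions, each ortho to the 7-OH and para to the 5-OH, so an electrophilic acylation has no regiochemical choice. Both stereocentres are bought with acid 24 and carried in through chloride 25. The forward reaction must acylate twice without enolising the new ketones.

**Silyl ethers (23 to 22).** The two Si–O bonds are the only difference. The silyl groups are not protecting groups added on purpose but the trace left by the ring-forming step, and they are removed before acylation so that the 7-OH can direct the electrophile to C8.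

**Both arenes (22 to 12 and two molecules of 19).** In each half the bonds C5–C6, C7–C8 and C4a–C5 are cut. This takes ring A apart into the ketene carbon and sp2 carbons of cyclobutenone 19 and one siloxyalkyne arm of 12. It is the only disconnection that removes all the regiochemical problems at once. The oxygen pattern, the position of the bridge and the fusion of ring B follow from the polarity of the partners. The bridge needs no separate arene–carbon bond formation, because it is already the carbon between the two alkynes. In the forward direction 19 must open to vinylketene 20, which must add to each alkyne with the bridge-bearing carbon on the ketene carbon, passing through the half-annulated 21.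

**Siloxyalkynes (12 to 9).** The two C(sp)–O bonds are cut. The terminal diyne 9 is oxidised at both acetylide carbons (10, then the bis-ynolate 11) by a peroxide oxygen donor and capped on oxygen with a bulky silyl triflate. This puts the sensitive ynol ethers in place one step before they are used.

**Skipped diyne (9 to 8 to 5 to 4 to 1 and 2).** The two C(sp3)–C(sp) bonds at the future bridge carbon are cut. That carbon is the carbonyl carbon of aldehyde 1. The first alkyne arrives by acetylide addition (3 to 4). The second replaces the hydroxyl through the cobalt-stabilised cation 6, because a direct displacement at a propargylic centre would leak to allenes. Complex 5 confines the charge to the propargylic carbon and gives 7, which is demetallated to 8. The silyl caps from 2 keep both alkyne termini inert until step 4.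

**Cyclobutenone (19 to 17 to 16 to 15).** The C1=C8 double bond of 19 is traced to ketone 17 through silyl enol ether 18. The four-membered ring is cut at C6–C7 and C1–C8, a ketene–enol ether cycloaddition of dihydropyran 15 with a dichlorinated ketene made in the flask, followed by dechlorination of 16. The polarity of the enol ether puts the carbonyl next to the non-oxygenated fusion carbon, as 19 requires.

**Dihydropyran (15 to 13 and 14).** O1–C2 and C3–C4 of the pyran are cut in a hetero-Diels–Alder sense. Acrolein 13 is the oxadiene and 2-methylpropene 14 brings the gem-dimethyl carbon that ends as C2 of ring B.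

## Alternatives that were turned down

**Alternative 1:** Each ring B is disconnected at C4–C4a and O1–C2, leading back to the bis(1,1-dimethylpropargyl) aryl ether A2. On heating, each arene would undergo a [3,3] shift to C4a (the only free ortho position), then a hydrogen shift and an oxa-6π closure, giving the bis(2H-chromene) A1. One hydrogenation would then saturate C3=C4 and remove the two benzyl groups.
- For it: this cascade is among the best-precedented chromene syntheses and runs without reagents, and on reliability of the key step it is stronger than the chosen route.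
- Against it: A2 is already the complete hexasubstituted bis-arene. Its three oxygens per ring must be told apart (benzyl, tertiary propargyl, free), the hindered propargyl ether must be made on an oxygen ortho to the acyl group, and the bridge and the chiral acyl groups must be in place beforehand. The α-stereocentres then sit through prolonged heating next to free phenols.
- Comparison: the chosen route offers instead a short convergent assembly in which no phenol is ever differentiated by hand.

**Alternative 2:** The two C(=O)–Cα bonds are cut. A cationic rhodium precatalyst such as [Rh(C8H12)2]BF4 (monovalent rhodium) with a chiral bisphosphine would add each aldehyde C–H of the bis-salicylaldehyde A4 across one double bond of buta-1,3-diene A5. This would give the bis(2-methylbut-3-enoyl) compound A3, whose vinyl groups are then hydrogenated.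
- For it: both stereocentres are made late and by catalyst control, the ortho-OH is the chelating group this chemistry needs, and the racemisation risk of a Friedel–Crafts step is avoided. On this point it is stronger than the chosen route.
- Against it: it solves none of the skeletal problems, since A4 still needs both chromans, the bridge and two formylations. Branched versus linear addition to the unsubstituted diene A5 and the enantioselectivity with it are unsecured. In A3 the α-hydrogen is both allylic and α to a ketone, so migration into conjugation would erase the centre. Two independent events also turn any shortfall in selectivity into diastereomers.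
- Comparison: the chosen route takes both centres from 24 with fixed configuration and spends its risk on the skeleton.

**Alternative 3:** O1–C8a is cut in both halves. Pd(OAc)2 with a bulky 2-(di-tert-butylphosphino)biaryl ligand and Cs2CO3 would couple each tertiary alcohol of the dibromide A7 with its neighbouring C–Br bond, closing both rings B to the tetra-O-benzyl ether A6, which is then hydrogenolysed.
- For it: intramolecular aryl etherification to six-membered rings is known, the regiochemistry is unambiguous, and a tertiary alkoxide cannot undergo β-hydride elimination. In precedent it is stronger than the chosen key step.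
- Against it: the bromide is flanked by an acyl group and an alkyl chain on a fully substituted ring, so oxidative addition and the C–O reductive elimination of a tertiary alkoxide are both at their steric limit. The ketone α-stereocentres are exposed to hot carbonate. A7 demands a long linear build-up with four benzyl ethers and two regiodefined brominations.
- Comparison: the chosen route needs no halogen, no protecting group on oxygen and no phenol cyclisation, because ring B arrives ready-made inside 19.

Key step: step 10

Remark on the chemistry: intermediates 4–7, 16–19 and 21 are racemates (one enantiomer is drawn where a relative configuration exists). All their stereocentres are destroyed or become non-stereogenic before 26, so only the two (R) centres of 24 matter. Compounds 1 and 24 are taken as purchasable.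

## Route

Step 1
Reactants: 1 6-methylheptanal; 2 ethynyltrimethylsilane
Product: 4 rac-8-methyl-1-(trimethylsilyl)non-1-yn-3-ol, via lithium (trimethylsilyl)acetylide 3 (not isolated)
Conditions: 2, nBuLi, THF, −78 °C; then 1, −78 → 0 °C; aq NH4Cl
Reagents that add atoms: none
Why: 1,2-addition of a lithium acetylide to an unhindered aliphatic aldehyde. The carbinol centre forms racemic, which does not matter because it is ionised in step 3 and ends as the non-stereogenic bridge carbon.

Step 2
Reactants: 4 rac-8-methyl-1-(trimethylsilyl)non-1-yn-3-ol
Product: 5 hexacarbonyldicobalt complex of 4 (both alkyne carbons bridge the Co–Co bond)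
Conditions: Co2(CO)8, CH2Cl2, 20 °C
Reagents that add atoms: octacarbonyldicobalt, O=C=[Co](=C=O)(=C=O)(=C=O)[Co](=C=O)(=C=O)(=C=O)=C=O
Why: Alkynes displace two carbonyl ligands of Co2(CO)8 at room temperature to give stable bridging alkyne complexes. This is the first stage of a Nicholas reaction.

Step 3
Reactants: 5 hexacarbonyldicobalt complex of 4; 2 ethynyltrimethylsilane (as its dimethylaluminium acetylide)
Product: 8 3-(5-methylhexyl)-1,5-bis(trimethylsilyl)penta-1,4-diyne, via cobalt-stabilised propargylic cation tetrafluoroborate 6 (not isolated), via hexacarbonyldicobalt complex of the diyne 7 (not isolated)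
Conditions: HBF4·OEt2, CH2Cl2, −78 °C; Me2AlC≡CSiMe3 (from 2, nBuLi, Me2AlCl; 2.5 equiv), −78 → 0 °C; then (NH4)2Ce(NO3)6, acetone, 0 °C
Reagents that add atoms: dimethyl[(trimethylsilyl)ethynyl]aluminium (made from 2), C[Al](C)C#C[Si](C)(C)C
Why: Nicholas reaction. The cobalt cluster stabilises the secondary propargylic cation and confines attack to the propargylic carbon, so the alkynyl group of the alane (transferred in preference to methyl) gives the 1,4-diyne and no allene. Oxidation of the cluster by tetravalent cerium then frees 8 without base.

Step 4
Reactants: 8 3-(5-methylhexyl)-1,5-bis(trimethylsilyl)penta-1,4-diyne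
Product: 9 3-(5-methylhexyl)penta-1,4-diyne
Conditions: K2CO3 (0.2 equiv), MeOH, 0 → 20 °C
Reagents that add atoms: none
Why: Methanolysis of both alkynyl–silicon bonds by catalytic methoxide. The base is weak and the contact short, so the doubly propargylic hydrogen should stay and the skipped diyne should not isomerise to an allenyne.

Step 5
Reactants: 9 3-(5-methylhexyl)penta-1,4-diyne
Product: 12 3-(5-methylhexyl)-1,5-bis(triisopropylsilyloxy)penta-1,4-diyne, via dilithium diacetylide 10 (not isolated), via dilithium bis(ynolate) 11 (not isolated)
Conditions: LiN(SiMe3)2 (2.2 equiv), THF, −78 °C; LiOOtBu (from tBuOOH and LiN(SiMe3)2, 2.4 equiv), −78 → 0 °C; iPr3SiOTf (2.4 equiv), −78 → 0 °C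
Reagents that add atoms: tert-butyl hydroperoxide (used as LiOOtBu), CC(C)(C)OO; triisopropylsilyl trifluoromethanesulfonate, CC(C)[Si](C(C)C)(C(C)C)OS(=O)(=O)C(F)(F)F
Why: Julia-type oxidation of lithium acetylides. Each acetylide carbon attacks the peroxide oxygen of LiOOtBu to give a lithium ynolate, which the bulky silyl triflate captures on oxygen. The hindered amide removes the two sp C–H hydrogens but should be too weak at −78 °C to remove the doubly propargylic one.

Step 6
Reactants: 13 acrolein; 14 2-methylpropene
Product: 15 2,2-dimethyl-3,4-dihydro-2H-pyran
Conditions: excess 14, hydroquinone (cat.), benzene, sealed autoclave, 190 °C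
Reagents that add atoms: none
Why: Thermal hetero-Diels–Alder reaction with inverse electron demand, acrolein acting as the 1-oxadiene. The oxygen bonds to the more substituted alkene carbon, which bears the positive charge in the asynchronous transition state, so the 2,2-dimethyl isomer should form.

Step 7
Reactants: 15 2,2-dimethyl-3,4-dihydro-2H-pyran
Product: 16 rac-(1R,6S)-8,8-dichloro-3,3-dimethyl-2-oxabicyclo[4.2.0]octan-7-one (cis-fused)
Conditions: Cl2CHCOCl, Et3N, hexane, 0 → 20 °C (slow addition)
Reagents that add atoms: dichloroacetyl chloride (source of dichloroketene), O=C(Cl)C(Cl)Cl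
Why: Ketene–enol ether [2+2] cycloaddition. The nucleophilic β-carbon of the enol ether bonds to the ketene carbonyl carbon, so the carbonyl ends next to the non-oxygenated fusion carbon. Suprafacial addition to the ring alkene sets the two new stereocentres cis, as a racemate.

Step 8
Reactants: 16 rac-(1R,6S)-8,8-dichloro-3,3-dimethyl-2-oxabicyclo[4.2.0]octan-7-one
Product: 17 rac-(1S,6S)-3,3-dimethyl-2-oxabicyclo[4.2.0]octan-7-one (cis-fused)
Conditions: Zn dust, AcOH, 20 °C
Reagents that add atoms: none
Why: Reductive removal of both α-chlorine atoms through zinc enolates, the standard follow-up to dichloroketene adducts of enol ethers. The fusion stereocentres are untouched; the descriptor at C1 changes only because the priorities change.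

Step 9
Reactants: 17 rac-(1S,6S)-3,3-dimethyl-2-oxabicyclo[4.2.0]octan-7-one
Product: 19 rac-3,3-dimethyl-2-oxabicyclo[4.2.0]oct-1(8)-en-7-one, via trimethylsilyl enol ether 18 (not isolated)
Conditions: LiN(iPr)2, Me3SiCl, THF, −78 °C (internal quench); then Pd(OAc)2 (1.05 equiv), MeCN, 20 °C
Reagents that add atoms: none
Why: Saegusa–Ito dehydrogenation. Kinetic deprotonation at the C8 methylene with immediate silylation should give 18 before the ring oxygen can be eliminated. Pd(OAc)2 then forms the C8-bound palladium enolate on the convex face, syn to H–C1, and β-hydride elimination gives the vinylogous ester 19, whose only stereocentre (C6, racemic) disappears in step 10.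

Step 10
Reactants: 12 3-(5-methylhexyl)-1,5-bis(triisopropylsilyloxy)penta-1,4-diyne; 19 rac-3,3-dimethyl-2-oxabicyclo[4.2.0]oct-1(8)-en-7-one (3 equiv)
Product: 22 6,6'-(6-methylheptane-1,1-diyl)bis[2,2-dimethyl-7-(triisopropylsilyloxy)chroman-5-ol], via pyranylketene 20 (not isolated), via monoannulated siloxyalkyne 21 (not isolated)
Conditions: toluene, 80 → 110 °C, argon, sealed tube
Reagents that add atoms: none
Why: Proposed new method: on heating, 19 should open by four-electron conrotatory cleavage of its C6–C7 bond to vinylketene 20, the ring methylene being forced outward because the new double bond lies inside the pyran; the bridge-bearing carbon of each siloxyalkyne of 12 then attacks the ketene carbonyl carbon in a [2+2] cycloaddition, the resulting 4-alkenyl-3-siloxycyclobutenone opens again to a dienylketene, and 6π electrocyclisation with tautomerisation gives the phenol. The closest known reaction type is the Danheiser benzannulation of simple cyclobutenones with triisopropylsiloxyalkynes to resorcinol monosilyl ethers; untested here are a bicyclic 3-alkoxycyclobutenone, whose enone is a vinylogous ester, and two annulations on one skipped diyne. Ring A and ring A' are each closed by the thermal 6π electrocyclisation (bond C4a–C5) after C5–C6 and C7–C8 have formed in the [2+2] step, and both rings B arrive intact and simply become fused. No stereocentre is created: the one stereocentre of 19 becomes aromatic C4a, 21 is a racemate at the bridge, and the bridge carbon of 22 carries two identical arenes. The selectivity needed is regiochemical, and the oxygen of the siloxyalkyne secures it by making the non-oxygenated alkyne carbon the nucleophile, so that this carbon ends as C6 between OH and OSi while the enol-ether carbon of 19 ends para to it as C8a and the sp3 fusion carbon as C4a. In 20 the allylic ring methylene is trans to the ketene arm, which shuts off the 1,5-hydrogen shift that destroys many vinylketenes, and the doubly propargylic hydrogen of 12 is safe because the reaction needs no base or catalyst. The excess of 19 covers ketene lost to dimerisation and to esterification of the new phenols.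

Step 11
Reactants: 22 6,6'-(6-methylheptane-1,1-diyl)bis[2,2-dimethyl-7-(triisopropylsilyloxy)chroman-5-ol]
Product: 23 6,6'-(6-methylheptane-1,1-diyl)bis(2,2-dimethylchroman-5,7-diol)
Conditions: Bu4NF, AcOH, THF, 0 °C, degassed
Reagents that add atoms: none
Why: Fluoride cleaves aryl silyl ethers rapidly. The acetic acid buffer keeps the very electron-rich product as neutral phenols and so limits air oxidation.

Step 12
Reactants: 24 (R)-2-methylbutanoic acid
Product: 25 (R)-2-methylbutanoyl chloride
Conditions: (COCl)2, DMF (cat.), CH2Cl2, 0 → 20 °C
Reagents that add atoms: oxalyl chloride, O=C(Cl)C(=O)Cl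
Why: Acid chloride formation through the Vilsmeier-type chloroiminium species. No amine base is present, so no ketene can form and the α-stereocentre should stay (R); 25 is used crude.

Step 13
Reactants: 23 6,6'-(6-methylheptane-1,1-diyl)bis(2,2-dimethylchroman-5,7-diol); 25 (R)-2-methylbutanoyl chloride
Product: 26 6,6'-(6-methylheptane-1,1-diyl)bis{5,7-dihydroxy-2,2-dimethyl-8-[(2R)-2-methylbutanoyl]chroman} (target, CNP0324275.1)
Conditions: TiCl4 (6 equiv), 25 (2.4 equiv), CH2Cl2, −20 → 0 °C; aq HCl
Reagents that add atoms: none
Why: Friedel–Crafts C-acylation directed by the titanium phenoxide to C8 and C8', the only unsubstituted ring positions, each ortho to the 7-oxygen and para to the 5-oxygen. Both stereocentres come unchanged from 25, and low temperature with chelation of each new ketone between carbonyl and ortho-phenoxide should hold back enolisation.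

## Compound list

1 | 6-methylheptanal | CC(C)CCCCC=O | starting material
2 | ethynyltrimethylsilane | C#C[Si](C)(C)C | starting material
3 | lithium (trimethylsilyl)acetylide | [Li]C#C[Si](C)(C)C | intermediate (not isolated)
4 | rac-8-methyl-1-(trimethylsilyl)non-1-yn-3-ol | CC(C)CCCCC(O)C#C[Si](C)(C)C | intermediate
5 | hexacarbonyldicobalt complex of 4 (racemate) | CC(C)CCCCC(O)C12[Co]3(=C=O)(=C=O)(=C=O)[Co]1(=C=O)(=C=O)(=C=O)C23[Si](C)(C)C | intermediate
6 | cobalt-stabilised propargylic cation tetrafluoroborate derived from 5 | CC(C)CCCC[CH+]C12[Co]3(=C=O)(=C=O)(=C=O)[Co]1(=C=O)(=C=O)(=C=O)C23[Si](C)(C)C.F[B-](F)(F)F | intermediate (not isolated)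
7 | hexacarbonyldicobalt complex of 8 at one alkyne (racemate) | CC(C)CCCCC(C#C[Si](C)(C)C)C12[Co]3(=C=O)(=C=O)(=C=O)[Co]1(=C=O)(=C=O)(=C=O)C23[Si](C)(C)C | intermediate (not isolated)
8 | 3-(5-methylhexyl)-1,5-bis(trimethylsilyl)penta-1,4-diyne | CC(C)CCCCC(C#C[Si](C)(C)C)C#C[Si](C)(C)C | intermediate
9 | 3-(5-methylhexyl)penta-1,4-diyne | CC(C)CCCCC(C#C)C#C | intermediate
10 | dilithium diacetylide of 9 | [Li]C#CC(CCCCC(C)C)C#C[Li] | intermediate (not isolated)
11 | dilithium bis(ynolate), dilithium 3-(5-methylhexyl)penta-1,4-diyne-1,5-diolate | [Li]OC#CC(CCCCC(C)C)C#CO[Li] | intermediate (not isolated)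
12 | 3-(5-methylhexyl)-1,5-bis(triisopropylsilyloxy)penta-1,4-diyne | CC(C)CCCCC(C#CO[Si](C(C)C)(C(C)C)C(C)C)C#CO[Si](C(C)C)(C(C)C)C(C)C | intermediate (precursor of the key step)
13 | acrolein | C=CC=O | starting material
14 | 2-methylpropene | C=C(C)C | starting material
15 | 2,2-dimethyl-3,4-dihydro-2H-pyran | CC1(C)CCC=CO1 | intermediate
16 | rac-(1R,6S)-8,8-dichloro-3,3-dimethyl-2-oxabicyclo[4.2.0]octan-7-one, cis-fused | O=C1C(Cl)(Cl)[C@@H]2OC(C)(C)CC[C@H]12 | intermediate
17 | rac-(1S,6S)-3,3-dimethyl-2-oxabicyclo[4.2.0]octan-7-one, cis-fused | O=C1C[C@@H]2OC(C)(C)CC[C@H]12 | intermediate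
18 | rac-(1S,6S)-3,3-dimethyl-7-(trimethylsilyloxy)-2-oxabicyclo[4.2.0]oct-7-ene, cis-fused | C[Si](C)(C)OC1=C[C@@H]2OC(C)(C)CC[C@H]12 | intermediate (not isolated)
19 | rac-3,3-dimethyl-2-oxabicyclo[4.2.0]oct-1(8)-en-7-one | O=C1C=C2OC(C)(C)CCC12 | intermediate (precursor of the key step)
20 | 2-(6,6-dimethyl-5,6-dihydro-4H-pyran-2-yl)ethen-1-one (pyranylketene) | O=C=CC1=CCCC(C)(C)O1 | intermediate (not isolated)
21 | rac-2,2-dimethyl-6-[8-methyl-1-(triisopropylsilyloxy)non-1-yn-3-yl]-7-(triisopropylsilyloxy)chroman-5-ol | CC(C)CCCCC(C#CO[Si](C(C)C)(C(C)C)C(C)C)c1c(O)c2c(cc1O[Si](C(C)C)(C(C)C)C(C)C)OC(C)(C)CC2 | intermediate (not isolated)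
22 | 6,6'-(6-methylheptane-1,1-diyl)bis[2,2-dimethyl-7-(triisopropylsilyloxy)chroman-5-ol] | CC(C)CCCCC(c1c(O)c2c(cc1O[Si](C(C)C)(C(C)C)C(C)C)OC(C)(C)CC2)c1c(O)c2c(cc1O[Si](C(C)C)(C(C)C)C(C)C)OC(C)(C)CC2 | intermediate (product of the key step)
23 | 6,6'-(6-methylheptane-1,1-diyl)bis(2,2-dimethylchroman-5,7-diol) | CC(C)CCCCC(c1c(O)c2c(cc1O)OC(C)(C)CC2)c1c(O)c2c(cc1O)OC(C)(C)CC2 | intermediate
24 | (R)-2-methylbutanoic acid | CC[C@@H](C)C(=O)O | starting material
25 | (R)-2-methylbutanoyl chloride | CC[C@@H](C)C(=O)Cl | intermediate
26 | 6,6'-(6-methylheptane-1,1-diyl)bis{5,7-dihydroxy-2,2-dimethyl-8-[(2R)-2-methylbutanoyl]chroman} | CC[C@@H](C)C(=O)c1c(O)c(C(CCCCC(C)C)c2c(O)c3c(c(C(=O)[C@H](C)CC)c2O)OC(C)(C)CC3)c(O)c2c1OC(C)(C)CC2 | target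

## Step count and least certain steps

Total: 13 steps. Longest linear sequence: 8 steps (1, 2, 3, 4, 5, 10, 11, 13) from 6-methylheptanal. The cyclobutenone arm (steps 6–9) and step 12 are convergent branches.

**Step 10 (key step).**
- What may go wrong: the vinylogous-ester stabilisation of 19 may raise the barrier to ring opening until the temperature needed overlaps with thermal oxygen-to-carbon silyl migration in the siloxyalkynes. The sequence may also stall after the first annulation, because the remaining alkyne of 21 sits beside a fully substituted arene, and the ketene may be drained by dimerisation or by acylating the new phenols.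
- Fallback, using known chemistry: it sets out from 1 and 25 and returns at 26. Phloroglucinol is condensed with 2-methylbut-3-en-2-ol under BF3·OEt2 to 2,2-dimethylchroman-5,7-diol F1. This is acylated with 25 under TiCl4 to (2R)-1-(5,7-dihydroxy-2,2-dimethylchroman-8-yl)-2-methylbutan-1-one F2, which is separated from its 6-acyl isomer. Two molecules of F2 are then joined at their free C6 positions by aldehyde 1 under mild acid or amine catalysis, through condensation to an ortho-quinone methide and conjugate addition of the second arene, giving 26 directly. The price is a regioisomer separation, which the main route avoids.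

**Step 9.**
- What may go wrong: the enolate may expel the ring oxygen by β-elimination before it is silylated, enolisation may occur towards the ring-fusion carbon, or 18 may be protodesilylated back to 17 on the palladium stage.
- Fallback: it sets out from 15 and returns at 19 without any enolate. Dihydropyran 15 is combined with (phenylsulfanyl)ketene, made from (phenylsulfanyl)acetyl chloride and Et3N. The cycloaddition has the same regiochemistry as step 7 and puts sulfur on C8, giving cis-fused 3,3-dimethyl-8-(phenylsulfanyl)-2-oxabicyclo[4.2.0]octan-7-one F3. Oxidation with mCPBA at −78 °C gives the sulfoxide F4. Gentle warming in toluene brings about syn-elimination towards H–C1, the only β-hydrogen, and delivers 19.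

**Step 5.**
- What may go wrong: the skipped diyne may undergo base-induced propargyl–allenyl isomerisation, the second acetylide may be oxidised incompletely, or silylation may occur on carbon to give a silylketene.
- Fallback: it sets out from 9 and returns at 11 and then 12, using electrophilic alkyne chemistry. Diyne 9 is treated with PhI(OH)OTs in CHCl3 over a desiccant to give the bis[alkynyl(phenyl)iodonium] ditosylate F5. Catalytic CuOTf in MeCN collapses this to the bis(alkynyl tosylate) F6. MeLi at −78 °C attacks sulfur and releases the bis-ynolate 11, which is silylated with iPr3SiOTf as in step 5.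

**Step 13.**
- What may go wrong: ipso-protonation at C6 may cleave or scramble the diarylmethine bridge before both arenes are deactivated, and the α-stereocentres may partly epimerise by enolisation of the Lewis-acid-bound ketones.
- Fallback: it sets out from 23 and 25 and returns at 26 by directed metalation instead of electrophilic substitution. Tetraol 23 is converted with MOMCl and iPr2NEt into its tetrakis(methoxymethyl) ether F7. Chloride 25 and N,O-dimethylhydroxylamine hydrochloride with pyridine give the Weinreb amide (2R)-N-methoxy-N,2-dimethylbutanamide F8. F7 is lithiated at C8 and C8', each flanked by two oxygens, with nBuLi and TMEDA in THF at 0 °C and quenched with F8. The tetrahedral adduct protects the stereocentres until work-up and gives the tetrakis(methoxymethyl) ether of the target F9. HCl in MeOH at 40 °C removes the acetals from the now deactivated arenes to give 26.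

## Further compounds

F1 | step 10 | 2,2-dimethylchroman-5,7-diol | CC1(C)CCc2c(O)cc(O)cc2O1
F2 | step 10 | (2R)-1-(5,7-dihydroxy-2,2-dimethylchroman-8-yl)-2-methylbutan-1-one | CC[C@@H](C)C(=O)c1c(O)cc(O)c2c1OC(C)(C)CC2
F3 | step 9 | cis-fused 3,3-dimethyl-8-(phenylsulfanyl)-2-oxabicyclo[4.2.0]octan-7-one (racemate, C8 epimers) | O=C1C(Sc3ccccc3)[C@@H]2OC(C)(C)CC[C@H]12
F4 | step 9 | cis-fused 3,3-dimethyl-8-(phenylsulfinyl)-2-oxabicyclo[4.2.0]octan-7-one (racemate, mixture at C8 and S) | O=C1C(S(=O)c3ccccc3)[C@@H]2OC(C)(C)CC[C@H]12
F5 | step 5 | [3-(5-methylhexyl)penta-1,4-diyne-1,5-diyl]bis(phenyliodonium) bis(4-methylbenzenesulfonate) | CC(C)CCCCC(C#C[I+]c1ccccc1)C#C[I+]c1ccccc1.Cc1ccc(cc1)S(=O)(=O)[O-].Cc1ccc(cc1)S(=O)(=O)[O-]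
F6 | step 5 | 3-(5-methylhexyl)penta-1,4-diyne-1,5-diyl bis(4-methylbenzenesulfonate) | CC(C)CCCCC(C#COS(=O)(=O)c1ccc(C)cc1)C#COS(=O)(=O)c1ccc(C)cc1
F7 | step 13 | 6,6'-(6-methylheptane-1,1-diyl)bis[5,7-bis(methoxymethoxy)-2,2-dimethylchroman] | CC(C)CCCCC(c1c(OCOC)c2c(cc1OCOC)OC(C)(C)CC2)c1c(OCOC)c2c(cc1OCOC)OC(C)(C)CC2
F8 | step 13 | (2R)-N-methoxy-N,2-dimethylbutanamide | CC[C@@H](C)C(=O)N(C)OC
F9 | step 13 | 6,6'-(6-methylheptane-1,1-diyl)bis{5,7-bis(methoxymethoxy)-2,2-dimethyl-8-[(2R)-2-methylbutanoyl]chroman} | CC[C@@H](C)C(=O)c1c(OCOC)c(C(CCCCC(C)C)c2c(OCOC)c3c(c(C(=O)[C@H](C)CC)c2OCOC)OC(C)(C)CC3)c(OCOC)c2c1OC(C)(C)CC2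
A1 | alternative 1 | 5,5'-di-O-benzyl bis(2H-chromene), the 3,4-didehydro target | CC(C)CCCCC(c1c(OCc2ccccc2)c2c(c(C(=O)[C@H](C)CC)c1O)OC(C)(C)C=C2)c1c(OCc2ccccc2)c2c(c(C(=O)[C@H](C)CC)c1O)OC(C)(C)C=C2
A2 | alternative 1 | bis(1,1-dimethylpropargyl) aryl ether precursor of A1 | CC(C)CCCCC(c1c(OCc2ccccc2)cc(OC(C)(C)C#C)c(C(=O)[C@H](C)CC)c1O)c1c(OCc2ccccc2)cc(OC(C)(C)C#C)c(C(=O)[C@H](C)CC)c1O
A3 | alternative 2 | 8,8'-bis[(R)-2-methylbut-3-enoyl] analogue of the target | CC(C)CCCCC(c1c(O)c2c(c(C(=O)[C@H](C)C=C)c1O)OC(C)(C)CC2)c1c(O)c2c(c(C(=O)[C@H](C)C=C)c1O)OC(C)(C)CC2
A4 | alternative 2 | 6,6'-(6-methylheptane-1,1-diyl)bis(5,7-dihydroxy-2,2-dimethylchroman-8-carbaldehyde) | CC(C)CCCCC(c1c(O)c2c(c(C=O)c1O)OC(C)(C)CC2)c1c(O)c2c(c(C=O)c1O)OC(C)(C)CC2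
A5 | alternative 2 | buta-1,3-diene | C=CC=C
A6 | alternative 3 | 5,5',7,7'-tetra-O-benzyl ether of the target | CC(C)CCCCC(c1c(OCc2ccccc2)c2c(c(C(=O)[C@H](C)CC)c1OCc3ccccc3)OC(C)(C)CC2)c1c(OCc2ccccc2)c2c(c(C(=O)[C@H](C)CC)c1OCc3ccccc3)OC(C)(C)CC2
A7 | alternative 3 | dibromo bis(tertiary alcohol) precursor of A6 | CC(C)CCCCC(c1c(OCc2ccccc2)c(CCC(C)(C)O)c(Br)c(C(=O)[C@H](C)CC)c1OCc3ccccc3)c1c(OCc2ccccc2)c(CCC(C)(C)O)c(Br)c(C(=O)[C@H](C)CC)c1OCc3ccccc3
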